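## Structural features

The target is a 2,3-dihydro-1,4-benzodioxine in which ring A is fused to the dioxane ring B (O1–C2–C3–O4); C2 carries ring C, a 3,4-dihydroxy-5-methoxyphenyl group, and C3 a hydroxymethyl group. Ring A is fully differentiated: C5, next to the carbon that holds O4, bears a methoxy group, and C7, para to O4 and meta to O1, bears an (E)-propenal chain. C2 and C3 are adjacent carbon–oxygen stereocentres, both (R), with the aryl and hydroxymethyl groups trans (diequatorial). The fragile parts are the free catechol of ring C (oxidation), the enal (nucleophiles, base) and the C2–O1 benzylic aryl ether, which can ionise in acid and, once the para-hydroxyl of ring C is free, can open to a quinone methide in base. The real difficulty is not the trans relationship, which is the thermodynamic one while C3 is epimerisable, but the combination of absolute configuration with the regiochemistry of an unsymmetrical catechol: O1 must end on the benzylic carbon and O4 on C3, not the reverse. The key step uses two facts: C2 is at the aldehyde oxidation level of ring C and can be tied to both O1 and O4 in a five-membered acetal, and a C7 carbonyl group para to O4 makes the two acetal oxygens electronically different. Inserting one carbon (C3) between C2 and O4 then builds ring B, both skeletal bonds at C3 and both stereocentres.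

## Logic of the disconnections

15 ⇒ 14. The two O–C(allyl) bonds on ring C are cut. The catechol is the function least able to survive oxidants and base, and a free para-hydroxyl on ring C would make C2 labile, so it stays masked to the end. The gain is that every earlier intermediate is a robust bis-ether. The demand is a deallylation that is neither basic nor aggressive towards the enal.

14 ⇒ 12 + 13. The C=C bond of the propenal chain at C7 is cut. An aryl aldehyde and a formyl-stabilised ylide are the natural partners for an (E)-enal, and the cut reduces the ring A substituent to one carbon. The forward step must stop after one homologation and tolerate the free C3 hydroxymethyl group.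

12 ⇒ 11. No skeletal bond is cut; the C7 formyl group is traced to a benzylic alcohol. Two primary alcohols are then told apart by position alone, without protecting groups. The forward step needs an oxidant selective for benzylic alcohols, which is only possible while the catechol is masked.

11 ⇒ 10. Both hydroxymethyl groups are traced to methyl esters. The C7 ester is the acceptor that differentiates O1 from O4 in the key step, and the C3 ester arrives with the inserted carbon and keeps C3 epimerisable until the trans relationship is secured. One reduction removes both handles; it must proceed without enolisation or β-elimination at C3.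

10 ⇒ 7 + 8 (through 9). The bonds C2–C3 and O4–C3 are cut, which takes C3 and its ester out of ring B and leaves C2 bound to both O1 and O4. This is the most simplifying cut: the ring, two skeletal bonds and both stereocentres trace back to 7, which may be racemic because its stereocentre is erased on ionisation, and to 8. The forward step demands ionisation at C2–O4 and not at C2–O1, facial control at the planar cation by a chiral counter-anion, capture of the diazonium carbon by O4 ahead of 1,2-shifts, and conversion of 9 into 10 without touching C2. The design of 7 answers these demands. Ring C carries allyl ethers, because acetal-type protecting groups would ionise and accept 8 under the same acid. Ring A stays at the ester level, because a formyl group would itself be homologated by 8 under acid. Both esters of 10 are methyl esters, so methoxide can equilibrate C3 without scrambling them.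

7 ⇒ 3 + 5 (through 6, with 4). The two acetal C–O bonds are cut. Both oxygens of 5 bind the same carbon, so no regiochemical question arises here; it is deferred to the key step, where the C7 ester answers it. The forward step must drive an exchange equilibrium and deliver an acid-labile product.

3 ⇒ 1 + 2. The two O–allyl bonds are cut, leading to purchasable materials; the forward step has to alkylate both phenols and therefore consumes two equivalents of 2.

## Other disconnections considered

Alternative 1: The cut removes both aryl–oxygen bonds of ring B (O1–C8a and O4–C4a). Ring A would come as the aryne A4, released by CsF from the silyl triflate A3. The C2–C3 unit, with both stereocentres in place, would come as the hydroxy peroxide A2. The product of the key step is A1. In the forward step the C2 alkoxide of A2 adds to C8a, the aryne carbon remote from the methoxy group. The aryl anion left at C4a attacks the peroxide oxygen on C3 with loss of the tert-butoxy group.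
- In favour: the stereocentres are made beforehand and no bond at C2 or C3 is broken, so this is better than the chosen plan on stereochemical security. The regiochemistry rests on the established polarisation of 3-alkoxyarynes, at least the equal of the electronic bias between the acetal oxygens of 7. The union is convergent.
- Against: A2 is a secondary peroxide with a C3–H next to a carbinol, so base-induced Kornblum–DeLaMare fragmentation and retro-aldol cleavage compete in the fluoride/alkoxide medium. An aryl anion tends to be protonated rather than to attack an O–O bond, and ring closure on peroxide oxygen is not an established aryne reaction. A2 is also a handling hazard.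
- Comparison: step economy is worse. A2 and A3 each need several steps, and after A1 an acetal hydrolysis, the two-carbon homologation and removal of silyl and MOM groups remain, against seven steps in all for the chosen plan. Mechanistically both plans hinge on an unproven ring-forming event. The chosen plan places the uncertainty in cation/diazo chemistry under catalytic acid; this one places it in a strongly basic medium that A2 may not survive.

Alternative 2: The cut removes C7–C(allyl) and O4–C3. The precursor is the O4 allyl ether A6, in which O1 is already bound to C2 and C3 is an oxirane carbon; the product is A5. On heating, the allyl group cannot stay at either ortho position of O4 (C5 carries the methoxy group, C8a carries O1), so a second [3,3] shift passes it to C7. The phenol so released opens the oxirane at C3 in a 6-exo closure with inversion.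
- In favour: the O1/O4 regiochemistry is fixed by construction, which is better than the chosen plan. C3 is set by a stereospecific SN2 opening, better in predictability. The three side-chain carbons arrive with no reagent and ring A needs no acceptor group, better in atom economy at that point. Both elementary events are individually known, which on mechanism is the equal of the chosen plan or better.
- Against: the stereochemical problem is moved into A6. Its C2–O1 bond must be made with defined configuration at a benzylic carbon that bears an electron-rich aryl group and sits next to an oxirane, where substitution is prone to ionisation. The rearrangement needs roughly 180–200 °C, at which a benzylic aryl ether, an aryl-substituted oxirane and MOM ethers are at risk (elimination, Meinwald-type rearrangement). The neutral phenol may need a base to open the oxirane, and 7-endo opening at the CH2 terminus competes.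
- Comparison: after A5 the allyl group must still be turned into the enal and the MOM groups removed, about as many steps as the chosen plan needs after 10. A6 is a much longer precursor than 7, so overall step economy is worse.

Alternative 3: The cut removes O1–C2 and O4–C4a, giving the cis-glycidate A8 and the fluoro phenol A9; the product is A7. The phenoxide of A9 would open A8 at the benzylic carbon with inversion, and the C3 alkoxide would then displace fluoride para to the formyl group. A cis-oxirane with one inversion gives the trans ring.
- In favour: it is a two-component convergent union, equal to the chosen plan. Regiochemistry is fixed by the position of the fluorine, which is better. Stereochemistry comes from a stereospecific opening, more predictable than ion-pair control as long as the opening stays SN2, which is better. Ring A is already at the aldehyde level, better on that point.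
- Against: enantiopure cis-glycidates with an electron-rich aryl group are hard to obtain, and their benzylic C–O bond ionises easily, which would erode inversion fidelity. The fluoroarene is activated only by a para-formyl group and deactivated by an ortho-methoxy group, so the displacement needs forcing basic conditions. Under these the α-alkoxy ester can cleave in retro-aldol fashion and the aldehyde can react. The C3 ester must later be reduced beside the C7 aldehyde or enal, which costs protection or a reduction–reoxidation that cancels the saving.
- Comparison: overall step count is comparable to the chosen plan, not shorter. Each elementary step is of a known kind, which is an advantage, but their one-pot combination on this substitution pattern is untested. The precursor 7 of the chosen plan is far easier to make than A8.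

Key step: step 3

Assumption: the enantiomer of the chiral acid that leads to the (2R) series is identified in a screen and the route is written for it; 8 is taken as a purchasable reagent and handled only as a dilute solution.

Remark on numbering and descriptors: locants follow O1–C2(aryl)–C3–O4 with methoxy on C5 and the carbon substituent on C7 throughout. C3 is (S) in 10 and (R) from 11 on, with no change in spatial arrangement, because the ester outranks C2 and the hydroxymethyl group does not. Stereoconvergence arises at the planar cation, not from the later C3 equilibration.

## Route

Step 1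
Reactants: 1 3,4-dihydroxy-5-methoxybenzaldehyde; 2 allyl bromide (first equivalent)
Product: 3 3,4-bis(allyloxy)-5-methoxybenzaldehyde
Conditions: 2 (2.5 equiv in all), K2CO3 (3 equiv), DMF, 60 °C
Reagents that add atoms: allyl bromide (second equivalent), C=CCBr
Why: Twofold Williamson etherification: each phenoxide of 1 is alkylated by one equivalent of the primary allylic bromide 2, so two equivalents are consumed; the aldehyde is inert and no stereocentre is involved.

Step 2
Reactants: 3 3,4-bis(allyloxy)-5-methoxybenzaldehyde; 4 trimethyl orthoformate; 5 methyl 3,4-dihydroxy-5-methoxybenzoate
Product: 7 racemic methyl 2-[3,4-bis(allyloxy)-5-methoxyphenyl]-7-methoxy-1,3-benzodioxole-5-carboxylate, via dimethyl acetal 6 (not isolated)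
Conditions: 3, 4, PPTS (cat.), MeOH, rt; evaporate; then 5, CSA (cat.), toluene, 5 Å MS, 80 °C; Et3N quench
Reagents that add atoms: none
Why: Acid-catalysed acetalisation with the orthoformate as water scavenger gives 6, and acid-catalysed transacetalisation with the catechol 5 is driven to the five-membered diaryloxy acetal by removal of methanol. The acetal carbon forms without control, so 7 is racemic, which the next step does not mind; the mild temperature spares the allyl ethers from Claisen rearrangement.

Step 3
Reactants: 7 racemic methyl 2-[3,4-bis(allyloxy)-5-methoxyphenyl]-7-methoxy-1,3-benzodioxole-5-carboxylate; 8 methyl diazoacetate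
Product: 10 dimethyl (2R,3S)-2-[3,4-bis(allyloxy)-5-methoxyphenyl]-5-methoxy-2,3-dihydro-1,4-benzodioxine-3,7-dicarboxylate (trans), via cis-(2R,3R) diester 9 (not isolated)
Conditions: chiral IDPi acid (confined imidodiphosphorimidate, 5 mol%), 8 (1.5 equiv, 1 M in CH2Cl2, syringe pump), CH2Cl2, 4 Å MS, −78 → −40 °C; then NaOMe (0.3 equiv), MeOH, 0 °C → rt; AcOH quench
Reagents that add atoms: none
Why: Proposed new method: the chiral acid reversibly ionises 7 at C2–O4 to a planar O1-oxocarbenium ion that is paired with the chiral anion and still tethered to the O4 phenol, so both enantiomers of 7 funnel into one intermediate; the nucleophilic carbon of 8 adds to C2, and the O4–H phenol, hydrogen-bonded to the anion, displaces N2 from the α-diazonium ester, forming C2–C3 and O4–C3 and returning the proton to the catalyst. The closest known reaction type is the BF3·OEt2-promoted formal insertion of diazoacetates into C–O bonds of acyclic acetals and orthoformates, together with chiral-anion-directed additions of carbon nucleophiles to oxocarbenium ions; neither has been shown as a ring expansion of a catechol benzylidene acetal. Ring B closes in 6-exo-tet mode by backside attack of O4 on C3. C2 is set in the C–C bond-forming event by the face of the cation that the confined anion leaves open and is not touched afterwards; C3 emerges as a kinetic mixture (9 and 10) and is then moved by methoxide-catalysed enolisation to the diequatorial trans arrangement dictated by C2. The step needs regioselection between the two acetal oxygens, which the C7 ester provides by making O4 the poorer donor and better nucleofuge and which the flanking C5 methoxy group reinforces sterically. It also needs oxygen capture to outrun 1,2-shifts of hydride or of ring C at the diazonium stage, which the ortho-tethered phenol favours by making capture intramolecular. Should the anion deprotonate the diazonium ion instead, the α-diazo ester so formed would be re-protonated by the strong acid and close in the same way. Slow addition of 8 at low temperature keeps acid-induced decomposition of the diazo ester below the rate of the productive path, and the matching methyl esters make the methoxide equilibration degenerate at both ester groups.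

Step 4
Reactants: 10 dimethyl (2R,3S)-2-[3,4-bis(allyloxy)-5-methoxyphenyl]-5-methoxy-2,3-dihydro-1,4-benzodioxine-3,7-dicarboxylate
Product: 11 [(2R,3R)-2-[3,4-bis(allyloxy)-5-methoxyphenyl]-5-methoxy-2,3-dihydro-1,4-benzodioxine-3,7-diyl]dimethanol
Conditions: LiAlH4, THF, −10 → 0 °C; aq. potassium sodium tartrate
Reagents that add atoms: none
Why: Hydride reduction of both methyl esters to primary alcohols; inverse addition at low temperature avoids enolisation at C3, which keeps its spatial arrangement and can no longer epimerise afterwards. Allyl ethers and the benzodioxane are inert.

Step 5
Reactants: 11 [(2R,3R)-2-[3,4-bis(allyloxy)-5-methoxyphenyl]-5-methoxy-2,3-dihydro-1,4-benzodioxine-3,7-diyl]dimethanol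
Product: 12 (2R,3R)-2-[3,4-bis(allyloxy)-5-methoxyphenyl]-3-(hydroxymethyl)-5-methoxy-2,3-dihydro-1,4-benzodioxine-7-carbaldehyde
Conditions: activated MnO2, CH2Cl2, rt
Reagents that add atoms: none
Why: Chemoselective benzylic oxidation: activated MnO2 oxidises the C7 benzylic alcohol and leaves the saturated primary alcohol at C3 untouched.

Step 6
Reactants: 12 (2R,3R)-2-[3,4-bis(allyloxy)-5-methoxyphenyl]-3-(hydroxymethyl)-5-methoxy-2,3-dihydro-1,4-benzodioxine-7-carbaldehyde; 13 (triphenylphosphoranylidene)acetaldehyde
Product: 14 (E)-3-[(2R,3R)-2-[3,4-bis(allyloxy)-5-methoxyphenyl]-3-(hydroxymethyl)-5-methoxy-2,3-dihydro-1,4-benzodioxin-7-yl]prop-2-enal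
Conditions: 13 (1.2 equiv), toluene, 85 °C
Reagents that add atoms: none
Why: Wittig olefination with a formyl-stabilised ylide should give the (E)-enal; the free alcohol is tolerated, and a small excess of 13 with monitoring limits a second homologation.

Step 7
Reactants: 14 (E)-3-[(2R,3R)-2-[3,4-bis(allyloxy)-5-methoxyphenyl]-3-(hydroxymethyl)-5-methoxy-2,3-dihydro-1,4-benzodioxin-7-yl]prop-2-enal
Product: 15 (E)-3-[(2R,3R)-2-(3,4-dihydroxy-5-methoxyphenyl)-3-(hydroxymethyl)-5-methoxy-2,3-dihydro-1,4-benzodioxin-7-yl]prop-2-enal (target)
Conditions: Pd(PPh3)4 (5 mol%), p-TolSO2H (2.2 equiv), THF, rt, degassed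
Reagents that add atoms: none
Why: Tsuji–Trost-type deallylation: Pd(PPh3)4 ionises each aryl allyl ether to a π-allyl complex of divalent palladium and the sulfinate captures the allyl fragment as a sulfone. The medium is non-basic, which spares the enal, the catechol being released and the C2 benzylic ether; carbon-acid scavengers of the barbiturate type are avoided because they would condense with the enal.

## Compound list

1 | 3,4-dihydroxy-5-methoxybenzaldehyde | COc1cc(C=O)cc(O)c1O | starting material
2 | allyl bromide | C=CCBr | starting material
3 | 3,4-bis(allyloxy)-5-methoxybenzaldehyde | C=CCOc1cc(C=O)cc(OC)c1OCC=C | intermediate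
4 | trimethyl orthoformate | COC(OC)OC | starting material
5 | methyl 3,4-dihydroxy-5-methoxybenzoate | COC(=O)c1cc(O)c(O)c(OC)c1 | starting material
6 | 1,2-bis(allyloxy)-5-(dimethoxymethyl)-3-methoxybenzene (not isolated) | COC(OC)c1cc(OC)c(OCC=C)c(OCC=C)c1 | intermediate
7 | racemic methyl 2-[3,4-bis(allyloxy)-5-methoxyphenyl]-7-methoxy-1,3-benzodioxole-5-carboxylate | COc1cc(C2Oc3cc(C(=O)OC)cc(OC)c3O2)cc(OCC=C)c1OCC=C | intermediate
8 | methyl diazoacetate | COC(=O)C=[N+]=[N-] | starting material
9 | dimethyl (2R,3R)-2-[3,4-bis(allyloxy)-5-methoxyphenyl]-5-methoxy-2,3-dihydro-1,4-benzodioxine-3,7-dicarboxylate (cis, not isolated) | COc1cc([C@H]2Oc3cc(C(=O)OC)cc(OC)c3O[C@H]2C(=O)OC)cc(OCC=C)c1OCC=C | intermediate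
10 | dimethyl (2R,3S)-2-[3,4-bis(allyloxy)-5-methoxyphenyl]-5-methoxy-2,3-dihydro-1,4-benzodioxine-3,7-dicarboxylate (trans) | COc1cc([C@H]2Oc3cc(C(=O)OC)cc(OC)c3O[C@@H]2C(=O)OC)cc(OCC=C)c1OCC=C | intermediate
11 | [(2R,3R)-2-[3,4-bis(allyloxy)-5-methoxyphenyl]-5-methoxy-2,3-dihydro-1,4-benzodioxine-3,7-diyl]dimethanol | COc1cc([C@H]2Oc3cc(CO)cc(OC)c3O[C@@H]2CO)cc(OCC=C)c1OCC=C | intermediate
12 | (2R,3R)-2-[3,4-bis(allyloxy)-5-methoxyphenyl]-3-(hydroxymethyl)-5-methoxy-2,3-dihydro-1,4-benzodioxine-7-carbaldehyde | COc1cc([C@H]2Oc3cc(C=O)cc(OC)c3O[C@@H]2CO)cc(OCC=C)c1OCC=C | intermediate
13 | (triphenylphosphoranylidene)acetaldehyde | O=CC=P(c1ccccc1)(c1ccccc1)c1ccccc1 | starting material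
14 | (E)-3-[(2R,3R)-2-[3,4-bis(allyloxy)-5-methoxyphenyl]-3-(hydroxymethyl)-5-methoxy-2,3-dihydro-1,4-benzodioxin-7-yl]prop-2-enal | COc1cc([C@H]2Oc3cc(/C=C/C=O)cc(OC)c3O[C@@H]2CO)cc(OCC=C)c1OCC=C | intermediate
15 | (E)-3-[(2R,3R)-2-(3,4-dihydroxy-5-methoxyphenyl)-3-(hydroxymethyl)-5-methoxy-2,3-dihydro-1,4-benzodioxin-7-yl]prop-2-enal | COc1cc([C@H]2Oc3cc(/C=C/C=O)cc(OC)c3O[C@@H]2CO)cc(O)c1O | target

## Step count and least certain steps

Total step count: 7. Longest linear sequence: 7 steps (1 → 3 → 7 → 10 → 11 → 12 → 14 → 15); 2, 4, 5, 8 and 13 enter as purchased materials.

Step 3 (key step, proposed new method). The most likely failures are: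
- proton transfer from the chiral acid to the diazo ester, with alkylation of the catalyst and loss of turnover;
- a 1,2-shift of hydride or of the electron-rich ring C at the diazonium stage instead of oxygen capture;
- ionisation at the other acetal oxygen, or participation of O1, which transposes the ring oxygens;
- insufficient facial discrimination in the ion pair;
- β-elimination with ring opening during the methoxide equilibration.

A run with BF3·OEt2 would serve as racemic reference and as a test of the insertion as such. The fallback uses known chemistry, sets out from 3, 5 and 8 and returns at 10. Roskamp homologation of 3 with 8 (SnCl2 or NbCl5 cat., CH2Cl2) would give methyl 3-[3,4-bis(allyloxy)-5-methoxyphenyl]-3-oxopropanoate F1. Bromination of its enol (NBS, cat. NH4OAc, Et2O) would give the racemic α-bromo keto ester F2. Alkylation of the more acidic O4–H of 5 with F2 (K2CO3, 1 equiv, acetone) would give the α-aryloxy β-keto ester F3, whose α-centre is configurationally labile. Transfer hydrogenation with dynamic kinetic resolution (RuCl(p-cymene)(TsDPEN), HCO2H–Et3N) would give the syn-(2S,3R) hydroxy ester F4; the catalyst enantiomer is chosen so that the syn product carries the (S) α-carbon. Acid-mediated cyclodehydration (TsOH, CH2Cl2, 0 °C) through the ring C-stabilised benzylic cation would close O1–C2 trans to the C3 ester and deliver 10. Here the C3 centre is set by the reduction and controls C2 in the thermodynamically guided closure. Any cis isomer would be equilibrated under the same acid by reversible ionisation at C2, not with methoxide, because in this sequence C3 carries the stereochemical information. The price is four more steps.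

Step 2. The most likely failures are incomplete exchange, because the equilibrium is not driven far enough with the less nucleophilic ester-bearing catechol, and hydrolytic loss of the electron-rich diaryloxy acetal during isolation. The fallback sets out from 3 and 5 and returns at 7: silylation of 5 (hexamethyldisilazane, cat. TMSCl) to methyl 3-methoxy-4,5-bis(trimethylsilyloxy)benzoate F5, then TMSOTf-catalysed silyl acetalisation of 3 with F5 (Noyori conditions, CH2Cl2, −78 °C, pyridine quench). This is irreversible because a disiloxane is formed, and it needs neither heat nor removal of methanol.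

Step 7. The most likely failures are conjugate addition of the sulfinic acid to the enal, opening at C2 once the para-hydroxyl of ring C is free, and air oxidation of the catechol during work-up. The fallback sets out from 14 and returns at 15: isomerisation of both allyl ethers with [Ir(cod)(PMePh2)2]PF6 (activated with H2, THF, rt) to the bis(prop-1-enyl) ether F6, then hydrolysis of the two enol ethers with dilute aqueous HCl in acetone. No nucleophile is present at any stage.

Step 6. The most likely failures are a second homologation of the product enal, which is more electrophilic than the electron-rich aldehyde 12, and sluggish conversion. The fallback sets out from 12 and returns at 14: Wittig reaction with methyl (triphenylphosphoranylidene)acetate to the (E)-acrylate F7, reduction with i-Bu2AlH (diisobutylaluminium hydride) to the allylic alcohol F8, and MnO2 oxidation of the allylic alcohol in the presence of the saturated one. This adds two steps but cannot over-homologate.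

## Further compounds

F1 | step 3 | methyl 3-[3,4-bis(allyloxy)-5-methoxyphenyl]-3-oxopropanoate | COC(=O)CC(=O)c1cc(OC)c(OCC=C)c(OCC=C)c1
F2 | step 3 | methyl 3-[3,4-bis(allyloxy)-5-methoxyphenyl]-2-bromo-3-oxopropanoate (racemic) | COC(=O)C(Br)C(=O)c1cc(OC)c(OCC=C)c(OCC=C)c1
F3 | step 3 | methyl 4-{[1-[3,4-bis(allyloxy)-5-methoxyphenyl]-3-methoxy-1,3-dioxopropan-2-yl]oxy}-3-hydroxy-5-methoxybenzoate (racemic, labile α-centre) | COC(=O)C(Oc1c(O)cc(C(=O)OC)cc1OC)C(=O)c1cc(OC)c(OCC=C)c(OCC=C)c1
F4 | step 3 | methyl (2S,3R)-3-[3,4-bis(allyloxy)-5-methoxyphenyl]-3-hydroxy-2-[2-hydroxy-6-methoxy-4-(methoxycarbonyl)phenoxy]propanoate | COC(=O)[C@@H](Oc1c(O)cc(C(=O)OC)cc1OC)[C@H](O)c1cc(OC)c(OCC=C)c(OCC=C)c1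
F5 | step 2 | methyl 3-methoxy-4,5-bis(trimethylsilyloxy)benzoate | COC(=O)c1cc(OC)c(O[Si](C)(C)C)c(O[Si](C)(C)C)c1
F6 | step 7 | (E)-3-[(2R,3R)-3-(hydroxymethyl)-5-methoxy-2-[3-methoxy-4,5-bis(prop-1-enyloxy)phenyl]-2,3-dihydro-1,4-benzodioxin-7-yl]prop-2-enal (propenyl geometry not defined) | COc1cc([C@H]2Oc3cc(/C=C/C=O)cc(OC)c3O[C@@H]2CO)cc(OC=CC)c1OC=CC
F7 | step 6 | methyl (E)-3-[(2R,3R)-2-[3,4-bis(allyloxy)-5-methoxyphenyl]-3-(hydroxymethyl)-5-methoxy-2,3-dihydro-1,4-benzodioxin-7-yl]prop-2-enoate | COc1cc([C@H]2Oc3cc(/C=C/C(=O)OC)cc(OC)c3O[C@@H]2CO)cc(OCC=C)c1OCC=C
F8 | step 6 | (E)-3-[(2R,3R)-2-[3,4-bis(allyloxy)-5-methoxyphenyl]-3-(hydroxymethyl)-5-methoxy-2,3-dihydro-1,4-benzodioxin-7-yl]prop-2-en-1-ol | COc1cc([C@H]2Oc3cc(/C=C/CO)cc(OC)c3O[C@@H]2CO)cc(OCC=C)c1OCC=C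
A1 | alternative 1 | tert-butyl{[(2R,3R)-7-(1,3-dioxolan-2-yl)-5-methoxy-2-[3-methoxy-4,5-bis(methoxymethoxy)phenyl]-2,3-dihydro-1,4-benzodioxin-3-yl]methoxy}dimethylsilane | COc1cc([C@H]2Oc3cc(C4OCCO4)cc(OC)c3O[C@@H]2CO[Si](C)(C)C(C)(C)C)cc(OCOC)c1OCOC
A2 | alternative 1 | (1R,2R)-2-(tert-butylperoxy)-3-[(tert-butyldimethylsilyl)oxy]-1-[3-methoxy-4,5-bis(methoxymethoxy)phenyl]propan-1-ol | COc1cc([C@@H](O)[C@H](OOC(C)(C)C)CO[Si](C)(C)C(C)(C)C)cc(OCOC)c1OCOC
A3 | alternative 1 | 5-(1,3-dioxolan-2-yl)-3-methoxy-2-(trimethylsilyl)phenyl trifluoromethanesulfonate | COc1cc(C2OCCO2)cc(OS(=O)(=O)C(F)(F)F)c1[Si](C)(C)C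
A4 | alternative 1 | 5-(1,3-dioxolan-2-yl)-3-methoxybenzyne (aryne carbons C1 and C2) | COC1=CC(C2OCCO2)=CC#C1
A5 | alternative 2 | [(2R,3R)-7-allyl-5-methoxy-2-[3-methoxy-4,5-bis(methoxymethoxy)phenyl]-2,3-dihydro-1,4-benzodioxin-3-yl]methanol | COc1cc([C@H]2Oc3cc(CC=C)cc(OC)c3O[C@@H]2CO)cc(OCOC)c1OCOC
A6 | alternative 2 | (2S)-2-{(R)-[2-(allyloxy)-3-methoxyphenoxy][3-methoxy-4,5-bis(methoxymethoxy)phenyl]methyl}oxirane | COc1cc([C@@H](Oc2cccc(OC)c2OCC=C)[C@@H]2CO2)cc(OCOC)c1OCOC
A7 | alternative 3 | methyl (2R,3S)-7-formyl-5-methoxy-2-[3-methoxy-4,5-bis(methoxymethoxy)phenyl]-2,3-dihydro-1,4-benzodioxine-3-carboxylate | COc1cc([C@H]2Oc3cc(C=O)cc(OC)c3O[C@@H]2C(=O)OC)cc(OCOC)c1OCOC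
A8 | alternative 3 | methyl (2S,3S)-3-[3-methoxy-4,5-bis(methoxymethoxy)phenyl]oxirane-2-carboxylate (cis) | COC(=O)[C@H]1O[C@H]1c1cc(OC)c(OCOC)c(OCOC)c1
A9 | alternative 3 | 4-fluoro-3-hydroxy-5-methoxybenzaldehyde | COc1cc(C=O)cc(O)c1F
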